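## Retrosynthetic overview

1. The N–O bond is made last, by oxygen transfer to the ring nitrogen of the N-deoxy pyridone (the proposed new step).
2. The C2=C3 bond of the trienone comes from a Claisen–Schmidt condensation of a 3-acetyl-4-hydroxy-2-pyridone with the (2E,4E,6R,8S)-dienal.
3. The dienal comes from two Wittig homologations of (2R,4S)-2,4-dimethylhexanal. Its C8–C9 bond (target numbering) is made by invertive coupling of tert-butyl (R)-lactate triflate with the Grignard reagent of (S)-1-bromo-2-methylbutane.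
4. Both C–O bonds of the cis-1,4-diol form in one photochemical step, a singlet-oxygen [4+2] cycloaddition to a 5-(cyclohexa-1,3-dienyl)pyridine, followed by hydrogenation (O–O, C=C, benzyl ethers).
5. Both rings are bought (5-bromo-2,4-dichloropyridine, cyclohexenone) and joined by Grignard addition and dehydration. The only ring formed is the transient 2,3-dioxabicyclo[2.2.2]octene, opened again in the same flask.

Assumption: C1′ and C4′ of the cyclohexane are read from the SMILES as the cis-1,4-diol (both OH on one face, pyridone trans to the 4-OH); compounds 1, 2, 11 and 13 are taken as commercial.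

## Route

Step 1
Reactants: 1 5-bromo-2,4-dichloropyridine; 2 cyclohex-2-en-1-one
Product: 5 2,4-dichloro-5-(cyclohexa-1,3-dien-1-yl)pyridine, via pyridylmagnesium chloride 3 (not isolated), via tertiary allylic alcohol 4 (not isolated)
Conditions: i-PrMgCl·LiCl (1.05 equiv), THF, −15 °C, 1 h; LaCl3·2LiCl (1.0 equiv), 2 (1.2 equiv), −15 → 0 °C; 2 M HCl, extraction into toluene; TsOH·H2O (5 mol%), toluene, 60 °C
Reagents that add atoms: none
Why: Bromine–magnesium exchange is selective for C–Br over C–Cl, LaCl3·2LiCl promotes clean 1,2-addition of the aryl Grignard reagent to the enone (Grignard addition), and acid-catalysed E1 dehydration under equilibrating conditions funnels the tertiary allylic alcohol to the linearly conjugated 1-aryl-1,3-diene, so no stereocentre has to be controlled.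

Step 2
Reactants: 5 2,4-dichloro-5-(cyclohexa-1,3-dien-1-yl)pyridine
Product: 7 1-[2,4-dichloro-5-(cyclohexa-1,3-dien-1-yl)pyridin-3-yl]ethan-1-one, via 3-lithiopyridine 6 (not isolated)
Conditions: LiN(i-Pr)2 (1.1 equiv), THF, −78 °C, 30 min; MeC(O)N(OMe)Me (1.3 equiv), −78 → −40 °C; H2O
Reagents that add atoms: N-methoxy-N-methylacetamide, CC(=O)N(C)OC
Why: Directed ortho-lithiation removes the only ring proton flanked by two chlorines (C3) faster than any allylic proton of the diene at −78 °C, and the Weinreb amide acylation stops at the ketone because the tetrahedral chelate survives until work-up.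

Step 3
Reactants: 7 1-[2,4-dichloro-5-(cyclohexa-1,3-dien-1-yl)pyridin-3-yl]ethan-1-one
Product: 8 1-[2,4-bis(benzyloxy)-5-(cyclohexa-1,3-dien-1-yl)pyridin-3-yl]ethan-1-one
Conditions: BnOH (2.4 equiv), NaH (2.3 equiv), THF, 0 °C → rt, 6 h
Reagents that add atoms: benzyl alcohol, OCc1ccccc1
Why: Twofold nucleophilic aromatic substitution (SNAr, addition–elimination) by benzyloxide at C4 and C2, both activated by the ring nitrogen and the ortho acetyl group, installs hydrogenolysable protecting groups without any strong base ever meeting the benzyl ethers.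

Step 4
Reactants: 8 1-[2,4-bis(benzyloxy)-5-(cyclohexa-1,3-dien-1-yl)pyridin-3-yl]ethan-1-one
Product: 10 3-acetyl-4-hydroxy-5-(cis-1,4-dihydroxycyclohexyl)pyridin-2(1H)-one, via endoperoxide 9 (not isolated)
Conditions: O2 (1 atm), tetraphenylporphyrin (1 mol%), white LEDs, EtOAc, 0 °C, 2 h; N2 purge; H2 (1 atm), 10% Pd/C, EtOAc–MeOH, rt, 6 h
Reagents that add atoms: oxygen, O=O
Why: Dye-sensitised photooxygenation delivers singlet oxygen to the s-cis diene in a suprafacial [4+2] cycloaddition so that both new C–O bonds lie on one face (cis-1,4), and the catalytic hydrogenation in the same flask cleaves the O–O bond without touching either C–O bond, saturates the alkene and hydrogenolyses both benzyl ethers, which fixes the cis-diol with the pyridone trans to the 4-OH.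

Step 5
Reactants: 11 tert-butyl (R)-lactate
Product: 12 tert-butyl (2R)-2-[(trifluoromethanesulfonyl)oxy]propanoate
Conditions: Tf2O (1.1 equiv), 2,6-lutidine (1.2 equiv), CH2Cl2, −78 → 0 °C; filtration through silica (pentane), used at once
Reagents that add atoms: trifluoromethanesulfonic anhydride, O=S(=O)(OS(=O)(=O)C(F)(F)F)C(F)(F)F
Why: O-Sulfonylation (triflation) of the secondary alcohol with a hindered pyridine base does not touch the C–O bond, so the bought (R) centre is kept and turned into a leaving group for an invertive substitution.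

Step 6
Reactants: 13 (S)-1-bromo-2-methylbutane; 12 tert-butyl (2R)-2-[(trifluoromethanesulfonyl)oxy]propanoate
Product: 15 tert-butyl (2R,4S)-2,4-dimethylhexanoate, via Grignard reagent 14 (not isolated)
Conditions: Mg (1.6 equiv), THF, 40 °C; solution of 14 (1.5 equiv) added to 12, ZnCl2 (5 mol%), THF, 0 °C, 3 h
Reagents that add atoms: none
Why: In this zinc-catalysed sp3–sp3 cross-coupling of a Grignard reagent with an α-triflyloxy ester the triorganozincate formed in the flask displaces triflate by SN2 with clean inversion, so the bought (R)-lactate centre becomes the (2R) centre (the descriptor is unchanged because the priorities change), while the bought (S) centre of 13 lies β to magnesium and is not touched.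

Step 7
Reactants: 15 tert-butyl (2R,4S)-2,4-dimethylhexanoate
Product: 17 (2E,4R,6S)-2,4,6-trimethyloct-2-enal, via aldehyde 16 (not isolated)
Conditions: i-Bu2AlH (1.15 equiv), toluene, −78 °C, 1 h; aq. KNaC4H4O6 work-up; dried toluene phase, Ph3P=C(Me)CHO (1.4 equiv), 85 °C, 18 h
Reagents that add atoms: 2-(triphenylphosphoranylidene)propanal, CC(C=O)=P(c1ccccc1)(c1ccccc1)c1ccccc1
Why: Low-temperature partial reduction of the tert-butyl ester stops at the tetrahedral aluminium hemiacetal, and the volatile, epimerisable aldehyde released on work-up is trapped without isolation in a Wittig olefination with the stabilised formyl ylide, which gives the (E)-trisubstituted enal while the α-stereocentre never meets a strong base.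

Step 8
Reactants: 17 (2E,4R,6S)-2,4,6-trimethyloct-2-enal
Product: 19 (2E,4E,6R,8S)-4,6,8-trimethyldeca-2,4-dienal, via dienyl dioxolane 18 (not isolated)
Conditions: [Ph3PCH2CH(OCH2CH2O)]Br (1.5 equiv), KOt-Bu (1.45 equiv), THF, 0 °C → rt; 1 M HCl, THF, rt, 2 h
Reagents that add atoms: (1,3-dioxolan-2-ylmethyl)triphenylphosphonium bromide, [Br-].C1COC(C[P+](c2ccccc2)(c2ccccc2)c2ccccc2)O1; water, O
Why: This Wittig two-carbon homologation with the dioxolane-masked formylmethylene ylide cannot over-homologate because the new aldehyde stays masked, and the acidic acetal hydrolysis releases the dienal while equilibrating any (2Z) isomer to the conjugated (2E,4E)-dienal.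

Step 9
Reactants: 10 3-acetyl-4-hydroxy-5-(cis-1,4-dihydroxycyclohexyl)pyridin-2(1H)-one; 19 (2E,4E,6R,8S)-4,6,8-trimethyldeca-2,4-dienal
Product: 20 4-hydroxy-5-(cis-1,4-dihydroxycyclohexyl)-3-[(2E,4E,6E,8R,10S)-6,8,10-trimethyldodeca-2,4,6-trienoyl]pyridin-2(1H)-one
Conditions: piperidine (0.5 equiv), EtOH, 4 Å molecular sieves, 60 °C, argon, dark
Reagents that add atoms: none
Why: In this Claisen–Schmidt-type aldol condensation under secondary-amine catalysis the acetyl group of the vinylogous acid (the reactivity known from dehydroacetic acid and 3-acetyl-4-hydroxy-2-pyridone chalcone syntheses) adds to the amine-activated aldehyde and the aldol loses water (E1cB) to the thermodynamic (2E)-alkene, with the existing stereocentres and the ring hydroxyls as spectators.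

Step 10
Reactants: 20 4-hydroxy-5-(cis-1,4-dihydroxycyclohexyl)-3-[(2E,4E,6E,8R,10S)-6,8,10-trimethyldodeca-2,4,6-trienoyl]pyridin-2(1H)-one
Product: 22 1,4-dihydroxy-5-(cis-1,4-dihydroxycyclohexyl)-3-[(2E,4E,6E,8R,10S)-6,8,10-trimethyldodeca-2,4,6-trienoyl]pyridin-2(1H)-one, via dipotassium salt 21 (not isolated)
Conditions: KN(SiMe3)2 (2.05 equiv), THF–DMF 4:1, −78 °C, 20 min; 2-(phenylsulfonyl)-3-phenyloxaziridine (1.05 equiv, slow addition), −78 → −40 °C, 1 h; AcOH (2.2 equiv)
Reagents that add atoms: 2-(phenylsulfonyl)-3-phenyloxaziridine, O=S(=O)(N1OC1c1ccccc1)c1ccccc1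
Why: Proposed new method: two equivalents of base remove only the 4-OH and N–H protons, and the resulting ambident pyridonate attacks the electrophilic oxygen of the N-sulfonyloxaziridine through its in-plane nitrogen lone pair (SN2 at oxygen with the sulfonimine as leaving group), nitrogen being the most basic unhindered site while C3 and C5 are fully substituted and the electron-poor trienone is not epoxidised by this reagent, so the cyclic hydroxamate forms directly; the closest known reactions are the oxaziridine hydroxylation of enolates, the oxaziridine oxidation of secondary amines to hydroxylamines, and the N-oxidation of silylated 2-pyridones with peroxomolybdenum reagents.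

## Compound list

1 | 5-bromo-2,4-dichloropyridine | Clc1cc(Cl)c(Br)cn1 | starting material
2 | cyclohex-2-en-1-one | O=C1C=CCCC1 | starting material
3 | (4,6-dichloropyridin-3-yl)magnesium chloride (LiCl complex) | Cl[Mg]c1cnc(Cl)cc1Cl | intermediate
4 | 1-(4,6-dichloropyridin-3-yl)cyclohex-2-en-1-ol (racemic) | OC1(C=CCCC1)c1cnc(Cl)cc1Cl | intermediate
5 | 2,4-dichloro-5-(cyclohexa-1,3-dien-1-yl)pyridine | Clc1cc(Cl)c(C2=CC=CCC2)cn1 | intermediate
6 | [2,4-dichloro-5-(cyclohexa-1,3-dien-1-yl)pyridin-3-yl]lithium | [Li]c1c(Cl)ncc(C2=CC=CCC2)c1Cl | intermediate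
7 | 1-[2,4-dichloro-5-(cyclohexa-1,3-dien-1-yl)pyridin-3-yl]ethan-1-one | CC(=O)c1c(Cl)ncc(C2=CC=CCC2)c1Cl | intermediate
8 | 1-[2,4-bis(benzyloxy)-5-(cyclohexa-1,3-dien-1-yl)pyridin-3-yl]ethan-1-one | CC(=O)c1c(OCc2ccccc2)ncc(C2=CC=CCC2)c1OCc1ccccc1 | intermediate
9 | 1-[2,4-bis(benzyloxy)-5-(2,3-dioxabicyclo[2.2.2]oct-5-en-1-yl)pyridin-3-yl]ethan-1-one (racemic) | CC(=O)c1c(OCc2ccccc2)ncc(C23OOC(C=C2)CC3)c1OCc1ccccc1 | intermediate
10 | 3-acetyl-4-hydroxy-5-(cis-1,4-dihydroxycyclohexyl)pyridin-2(1H)-one | CC(=O)c1c(O)c([C@]2(O)CC[C@@H](O)CC2)c[nH]c1=O | intermediate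
11 | tert-butyl (R)-lactate | C[C@@H](O)C(=O)OC(C)(C)C | starting material
12 | tert-butyl (2R)-2-[(trifluoromethanesulfonyl)oxy]propanoate | C[C@@H](OS(=O)(=O)C(F)(F)F)C(=O)OC(C)(C)C | intermediate
13 | (S)-1-bromo-2-methylbutane | CC[C@H](C)CBr | starting material
14 | [(2S)-2-methylbutyl]magnesium bromide | CC[C@H](C)C[Mg]Br | intermediate
15 | tert-butyl (2R,4S)-2,4-dimethylhexanoate | CC[C@H](C)C[C@@H](C)C(=O)OC(C)(C)C | intermediate
16 | (2R,4S)-2,4-dimethylhexanal | CC[C@H](C)C[C@@H](C)C=O | intermediate
17 | (2E,4R,6S)-2,4,6-trimethyloct-2-enal | CC[C@H](C)C[C@@H](C)/C=C(C)/C=O | intermediate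
18 | 2-[(3E,5R,7S)-3,5,7-trimethylnona-1,3-dien-1-yl]-1,3-dioxolane (1Z/1E mixture) | CC[C@H](C)C[C@@H](C)/C=C(C)/C=CC1OCCO1 | intermediate
19 | (2E,4E,6R,8S)-4,6,8-trimethyldeca-2,4-dienal | CC[C@H](C)C[C@@H](C)/C=C(C)/C=C/C=O | intermediate
20 | 4-hydroxy-5-(cis-1,4-dihydroxycyclohexyl)-3-[(2E,4E,6E,8R,10S)-6,8,10-trimethyldodeca-2,4,6-trienoyl]pyridin-2(1H)-one | CC[C@H](C)C[C@@H](C)/C=C(C)/C=C/C=C/C(=O)c1c(O)c([C@]2(O)CC[C@@H](O)CC2)c[nH]c1=O | intermediate
21 | dipotassium salt of 20 (4-oxido and ring-nitrogen anion) | CC[C@H](C)C[C@@H](C)/C=C(C)/C=C/C=C/C(=O)c1c([O-])c([C@]2(O)CC[C@@H](O)CC2)c[n-]c1=O.[K+].[K+] | intermediate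
22 | 1,4-dihydroxy-5-(cis-1,4-dihydroxycyclohexyl)-3-[(2E,4E,6E,8R,10S)-6,8,10-trimethyldodeca-2,4,6-trienoyl]pyridin-2(1H)-one | CC[C@H](C)C[C@@H](C)/C=C(C)/C=C/C=C/C(=O)c1c(O)c([C@]2(O)CC[C@@H](O)CC2)cn(O)c1=O | target

## Step count and risks

Total step count: 10.

Longest linear sequence: 6 steps (1 → 5 → 7 → 8 → 10 → 20 → 22; the side-chain branch 11 → 12 → 15 → 17 → 19 → 20 → 22 is equally long).

The three steps most likely to fail:

Step 10 (the proposed new N-hydroxylation). The dianion may react at oxygen, the hydroxamate product may be oxidised further, or the sulfonimine may trap the product. The fallback sets out from 20 and comes back at 22. Compound 20 is persilylated with HN(SiMe3)2 and Me3SiCl to 3-[(2E,4E,6E,8R,10S)-6,8,10-trimethyldodeca-2,4,6-trienoyl]-2,4-bis(trimethylsilyloxy)-5-[cis-1,4-bis(trimethylsilyloxy)cyclohexyl]pyridine F1. This neutral silyl imidate is oxidised at the ring nitrogen with MoO5·C5H5N·OP(NMe2)3 in CH2Cl2 at room temperature, the known N-hydroxylation of silylated 2-pyridones used for tenellin-type pyridones. Work-up with aqueous Na4EDTA and then dilute citric acid removes the silyl groups and gives 22.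

Step 9 (condensation). The acetyl group of the vinylogous acid may condense slowly, piperidine may add reversibly to the polyene, and a trienamine from 19 could erode the C8 centre. The fallback sets out from 10 and comes back at 20. N,O-Bis(trimethylsilyl)acetamide converts 10 into 1-{2,4-bis(trimethylsilyloxy)-5-[cis-1,4-bis(trimethylsilyloxy)cyclohexyl]pyridin-3-yl}ethan-1-one F2, in which the acetyl group is an ordinary aryl methyl ketone. LiN(i-Pr)2 (1.1 equiv) in THF at −78 °C gives the kinetic lithium enolate, which adds to 19, and the aldolate is acetylated in the flask with Ac2O. Work-up with methanolic citric acid strips the silyl ethers and gives the β-acetoxy ketone 3-[(4E,6E,8R,10S)-3-acetoxy-6,8,10-trimethyldodeca-4,6-dienoyl]-4-hydroxy-5-(cis-1,4-dihydroxycyclohexyl)pyridin-2(1H)-one F3 as a mixture of C3 epimers. DBU in THF at 0 °C eliminates acetic acid (E1cB) to give 20.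

Step 1 (addition and dehydration). Some conjugate addition or enolisation of 2 is possible, and the dehydration can leave the cross-conjugated 2-aryl-1,3-diene or dimerise the product. The fallback sets out from 1 and 2 and comes back at 5. Compound 2 is converted with Tf2O and 2,6-di-tert-butyl-4-methylpyridine into the linearly conjugated cyclohexa-1,3-dien-1-yl trifluoromethanesulfonate F4. Grignard reagent 3, made from 1 as in step 1, is transmetalated with ZnCl2 to (4,6-dichloropyridin-3-yl)zinc chloride F5. Negishi coupling of F5 with F4 (Pd(PPh3)4, 3 mol%, THF, room temperature) gives 5, with the diene position fixed by the triflate and the C–Cl bonds untouched at this temperature.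

Further compounds
F1 | step 10 | 3-[(2E,4E,6E,8R,10S)-6,8,10-trimethyldodeca-2,4,6-trienoyl]-2,4-bis(trimethylsilyloxy)-5-[cis-1,4-bis(trimethylsilyloxy)cyclohexyl]pyridine | CC[C@H](C)C[C@@H](C)/C=C(C)/C=C/C=C/C(=O)c1c(O[Si](C)(C)C)c([C@]2(O[Si](C)(C)C)CC[C@@H](O[Si](C)(C)C)CC2)cnc1O[Si](C)(C)C
F2 | step 9 | 1-{2,4-bis(trimethylsilyloxy)-5-[cis-1,4-bis(trimethylsilyloxy)cyclohexyl]pyridin-3-yl}ethan-1-one | CC(=O)c1c(O[Si](C)(C)C)c([C@]2(O[Si](C)(C)C)CC[C@@H](O[Si](C)(C)C)CC2)cnc1O[Si](C)(C)C
F3 | step 9 | 3-[(4E,6E,8R,10S)-3-acetoxy-6,8,10-trimethyldodeca-4,6-dienoyl]-4-hydroxy-5-(cis-1,4-dihydroxycyclohexyl)pyridin-2(1H)-one (C3 epimers) | CC[C@H](C)C[C@@H](C)/C=C(C)/C=C/C(OC(C)=O)CC(=O)c1c(O)c([C@]2(O)CC[C@@H](O)CC2)c[nH]c1=O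
F4 | step 1 | cyclohexa-1,3-dien-1-yl trifluoromethanesulfonate | O=S(=O)(OC1=CC=CCC1)C(F)(F)F
F5 | step 1 | (4,6-dichloropyridin-3-yl)zinc chloride | Cl[Zn]c1cnc(Cl)cc1Cl
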